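A small charge of solid substrate, 20 mM on Saturday, gives nearly the same percent curves as the 45 mM of Wednesday. So the fall of target reads as first order, and the 30 mM flask should share it.

| flask | solid substrate | remark | time |
|---|---|---|---|
| Saturday's | 20 mM | run made earlier |  |
| Wednesday's | 45 mM | run made earlier |  |
| flask | 30 mM |  | 1.5 h |

| run | time / min | solid substrate / % | target / % |
|---|---|---|---|
| Saturday's | 5.00 | 1.0 | 17.2 |
| Saturday's | 15.0 | 0 | 4.5 |
| Saturday's | 25.0 | 0.1 | 1.3 |
| Saturday's | 40.0 | 0 | 1.5 |
| Saturday's | 50.0 | 0 | 2.6 |
| Wednesday's | 5.00 | 0.7 | 19.4 |
| Wednesday's | 15.0 | 0 | 2.7 |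
| Wednesday's | 25.0 | 1.3 | 1.8 |
| Wednesday's | 40.0 | 0 | 0.8 |
| Wednesday's | 50.0 | 1.6 | 1.4 |

(standard deviation of a reading: 1 percentage point)

1. part of the solid substrate that has turned into other species by 1.5 h (what has only dissolved does not count)
2. target at 1.5 h, in percent of the solid substrate charged

- solid, in amounts per volume of the solution: solid substrate
- what was read earlier has a scatter of 1 percentage point, one standard deviation
- at the start none of the solid substrate is in solution
- what has only dissolved of solid substrate counts as not reacted

Two times matter: the fall half-life of target and the asked time. Averaged over both runs, target falls from 18.3% at 5.00 min to 3.60% at 15.0 min. That reads as a fall half-life, t_f, of 4.26 min. The asked time of 1.5 h is far longer than t_f. The fall count n, the asked time over t_f, is 21.1. After so many fall half-lives, the flask should read flat by then, at the level of the late readings.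

The forecast gives a conversion of 100% and target at 1.5%: “That suggests a small plateau, perhaps an equilibrium”.

The flask gives a conversion of 97.7% and target at 1.87%, so both numbers of the forecast stand inside the margins.

    starting material ⇌ target (K = 0.820, k = 0.0390 s⁻¹)
    starting material ⇌ isomer of the product (K = 42.0, k = 0.00630 s⁻¹)
    solid substrate ⇌ starting material, rate k3*(cs3 - [starting material]) while solid is left; crystals form when [starting material] > cs3 (solubility = 19.0 mM, k = 0.0450 s⁻¹)

At 0.750 h, which is 10.6 times t_f, the flask holds target at 1.88%, and still at 1.87% at 1.50 h. The material leaves through the path to isomer of the product: in the run without that path, conversion of solid substrate reaches 45.1% against 97.7%. The neighbour charged with 12 mM, counted with the same t_f, has the same n of 21.1, and its target stands at 1.87%.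

The numbers in the tables were computed on assumed constants, and the scatter is random.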